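**Plan**

Numbering (2H-cyclohepta[b]furan-2-one core): O1, C2 (lactone C=O), C3 (=CH2), C3a, C4 (CH2), C5 (C=O), C6 (Me), C7 (OH, butenoyl), C8 (O-acyl), C8a (O1).
Cuts, in retrosynthetic order: C8–O ester; lactone (to a 2-methylene-1,4-diol) and enone (to an allylic silyl ether); ring bond C3a–C4; C8a–C3a; C7–C6; butenoyl C(=O)–CH=.
Forward: L-threitol acetonide supplies the acyl carbon, C7, C8 and C8a; Ireland–Claisen adds C6–C5–C4; propenyllithium adds the side chain; Ni/Cr coupling adds C3a–C3(–C2)–CH2Si; anodic coupling closes the seven-membered ring; oxidative lactonization closes the lactone ring; acylation is last.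
Stereochemistry: C8 from L-tartaric acid; C7 and C6 from the Claisen step (face anti to the C8a arm, chair, E-crotyl); C8a from ligand-controlled Ni/Cr addition; C3a from the key step (allylic 1,3-strain); ester centre from (R)-2-methylbutanoic acid.
Enabling feature: the γ,δ-unsaturated ketone C5(=O)–C4H2–C3a–C3(=CH2). C4 is the unsubstituted α-carbon of the ring ketone and C3a is allylic to the exocyclic methylene of the lactone ring, so C3a–C4 is the bond that an enol ether radical cation (C4=C5) forms with an allylsilane (C3a=C3–CH2Si).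

Key step: step 15

Remark: the side-chain carbinol carbon made in step 6 is carried as both epimers (left undefined in the SMILES of 14–18 and 25–32), because step 17 returns it to the ketone.
Remark: (E)-but-2-en-1-ol, (E)-1-bromoprop-1-ene and (R)-2-methylbutanoic acid are taken as commercial single isomers.

**Route**

Step 1
Reactants: 1 2,3-O-isopropylidene-L-threitol
Product: 2 mono-PMB ether
Conditions: NaH (1.0 equiv), 4-methoxybenzyl chloride (1.0 equiv), Bu4NI (cat.), THF/DMF, 0 °C → rt
Reagents that add atoms: 4-methoxybenzyl chloride, COc1ccc(CCl)cc1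
Why: Williamson etherification of a C2-symmetric diol, so mono-alkylation with one equivalent of base should give a single mono-ether and no new stereocentre.

Step 2
Reactants: 2 mono-PMB ether
Product: 4 dioxolane carboxylic acid, via aldehyde 3 (not isolated)
Conditions: TEMPO (0.2 equiv), PhI(OAc)2 (2.2 equiv), MeCN/H2O (1:1), rt
Reagents that add atoms: water, O
Why: Nitroxyl-catalysed oxidation of the primary alcohol through aldehyde 3 and its hydrate should give the acid while sparing the PMB ether and the acetonide; any epimerization α to the carboxyl is harmless because that centre is enolized in step 4.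

Step 3
Reactants: 4 dioxolane carboxylic acid; 5 (E)-but-2-en-1-ol
Product: 6 crotyl ester
Conditions: DCC, DMAP (cat.), CH2Cl2, 0 °C → rt
Reagents that add atoms: none
Why: Steglich esterification should join the acid to the allylic alcohol under neutral conditions without allylic transposition.

Step 4
Reactants: 6 crotyl ester
Product: 9 Claisen acid, via silyl ketene acetal 7 (not isolated), via trimethylsilyl ester 8 (not isolated)
Conditions: LiN(iPr)2, Me3SiCl/Et3N (in situ), THF, −78 °C → rt; aq. citric acid work-up
Reagents that add atoms: none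
Why: Ireland–Claisen rearrangement: silylation in situ should trap the lithium-chelated ester enolate (OSiMe3 cis to the ring oxygen) before the β-oxygen can be expelled, and the [3,3] shift through a chair with the E-crotyl methyl equatorial and the allyl unit adding to the ketene acetal face anti to the CH2OPMB arm should set C7 (quaternary) and C6 (methyl) together, both relayed from the tartrate-derived C8 centre.

Step 5
Reactants: 9 Claisen acid; 10 (E)-1-bromoprop-1-ene
Product: 13 propenyl ketone, via propenyllithium 11 (not isolated), via dilithium gem-diolate 12 (not isolated)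
Conditions: 10, t-BuLi, Et2O, −78 °C; then 9, −78 → 0 °C; inverse quench into cold aq. NH4Cl
Reagents that add atoms: none
Why: Ketone synthesis from a carboxylic acid and two equivalents of an organolithium: halogen–lithium exchange keeps the E geometry, and the dilithium gem-diolate 12 should resist a second addition until hydrolysis releases the enone.

Step 6
Reactants: 13 propenyl ketone
Product: 14 allylic alcohol
Conditions: NaBH4, CeCl3·7H2O, MeOH, −40 °C
Reagents that add atoms: none
Why: Luche 1,2-reduction should mask the enone as an allylic alcohol; the new carbinol centre need not be controlled because it is re-oxidized in step 17.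

Step 7
Reactants: 14 allylic alcohol
Product: 15 TBS ether
Conditions: TBSOTf, 2,6-lutidine, CH2Cl2, −78 → 0 °C
Reagents that add atoms: tert-butyldimethylsilyl triflate, CC(C)(C)[Si](C)(C)OS(=O)(=O)C(F)(F)F
Why: Silyl triflate silylation is used because the carbinol is flanked by a quaternary carbon; the ether keeps this position inert through the oxidations and the anodic step.

Step 8
Reactants: 15 TBS ether
Product: 16 methyl ketone
Conditions: PdCl2 (10 mol%), CuCl, O2 (1 atm), DMF/H2O (7:1), rt
Reagents that add atoms: water, O
Why: Tsuji–Wacker oxidation (O2 as terminal oxidant) should convert the terminal vinyl group into the C5 methyl ketone with Markovnikov selectivity, the 1,2-disubstituted propenyl alkene reacting far more slowly.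

Step 9
Reactants: 16 methyl ketone
Product: 17 primary alcohol
Conditions: DDQ, CH2Cl2/pH 7 buffer (10:1), 0 °C
Reagents that add atoms: none
Why: Oxidative cleavage of the PMB ether by DDQ (hydride abstraction from the electron-rich benzylic position) should free the C8a hydroxymethyl group without touching the silyl ether, ketone or acetonide.

Step 10
Reactants: 17 primary alcohol
Product: 18 aldehyde
Conditions: Dess–Martin periodinane, NaHCO3, CH2Cl2, 0 °C → rt
Reagents that add atoms: none
Why: Buffered Dess–Martin oxidation should give the α-alkoxy aldehyde without epimerization at C8; it is used at once.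

Step 11
Reactants: 19 prop-2-yn-1-ol; 20 (trimethylsilyl)methylmagnesium chloride
Product: 22 iodo allylic alcohol, via alkenylmagnesium chloride 21 (not isolated)
Conditions: 20 (2.5 equiv), CuI (10 mol%), Et2O, 0 °C → reflux; then I2, −78 → 0 °C
Reagents that add atoms: iodine, II
Why: Copper-catalysed anti-carbomagnesiation of propargyl alcohol: the magnesium alkoxide directs the Grignard carbon to C2 and magnesium to C3 cis to the CH2O group, and iodinolysis with retention should give one alkene isomer.

Step 12
Reactants: 22 iodo allylic alcohol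
Product: 23 vinyl iodide TBS ether
Conditions: TBSCl, imidazole, CH2Cl2, rt
Reagents that add atoms: tert-butyldimethylsilyl chloride, CC(C)(C)[Si](C)(C)Cl
Why: Standard silylation protects the future C2 oxygen for the coupling and the anodic step.

Step 13
Reactants: 18 aldehyde; 23 vinyl iodide TBS ether
Product: 25 C8a allylic alcohol, via alkenylchromium dichloride 24 (not isolated)
Conditions: CrCl2 (4 equiv), NiCl2 (2 mol%), chiral oxazoline–sulfonamide ligand, Et3N, THF, rt
Reagents that add atoms: none
Why: Nozaki–Hiyama–Kishi coupling: zerovalent nickel inserts into the C–I bond and transmetalation gives alkenylchromium 24 with retention of alkene geometry, which adds to the aldehyde and leaves the methyl ketone untouched; the new C8a carbinol centre is set by the chiral sulfonamide ligand on chromium (enantiomer chosen for the threo, anti-Felkin epimer), which has to override the weak Felkin–Anh preference of the acetonide aldehyde.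

Step 14
Reactants: 25 C8a allylic alcohol
Product: 27 silyl enol ether, via silyl ether ketone 26 (not isolated)
Conditions: TBSOTf (2.5 equiv), Et3N, CH2Cl2, −78 → 0 °C
Reagents that add atoms: tert-butyldimethylsilyl triflate, CC(C)(C)[Si](C)(C)OS(=O)(=O)C(F)(F)F
Why: Silyl triflate/amine silylation of the alcohol followed by soft enolization of the methyl ketone should give the terminal (C4=C5) silyl enol ether, since the other α-carbon is tertiary and sits next to the quaternary C7.

Step 15
Reactants: 27 silyl enol ether
Product: 28 cycloheptanone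
Conditions: RVC anode, Pt cathode, undivided cell, constant current (8 mA, 2.2 F/mol), LiClO4 (0.1 M), 2,6-lutidine, MeOH/CH2Cl2 (1:4), rt
Reagents that add atoms: none
Why: Anodic one-electron oxidation of the silyl enol ether (C4=C5) gives a radical cation whose terminal carbon C4 is attacked by the γ-carbon (C3a) of the tethered allylsilane; the β-silyl cation at C3 loses Me3Si+ to methanol to give the exocyclic methylene, and a second electron transfer with loss of the silyl group from the oxocarbenium ion gives the C5 ketone. The closest known reaction type is the intramolecular anodic olefin coupling of enol ether radical cations with allylsilane terminators, and the anodic silyl enol ether–furan coupling that closes a seven-membered carbocycle is the closest ring-size precedent. The one ring that closes, the cycloheptanone, forms in the 7-exo-trig mode with respect to the allylsilane double bond (C3a attacked, C3 left outside the ring). The new stereocentre C3a is controlled by allylic 1,3-strain: the CH2OTBS group cis to C8a forces the C8a–H bond into the alkene plane, the tether (C8 side) and the OTBS group then lie on opposite faces, and because C4 can reach C3a only from the tether face the C3a–C3 bond should end up trans to the C8a oxygen. The step needs cyclization to outrun methanol trapping of the radical cation and attack by the 1,2-disubstituted propenyl alkene (a six-membered alternative); the low oxidation potential of the two electron-rich partners, the much higher nucleophilicity of a trisubstituted allylsilane, the low methanol content and the 2,6-lutidine buffer are expected to secure this. Bond formation at C3a and not at the CH2Si carbon is secured by the β-silicon effect.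

Step 16
Reactants: 28 cycloheptanone
Product: 29 triol
Conditions: HF·pyridine, pyridine, THF, 0 °C → rt
Reagents that add atoms: none
Why: Fluoride-mediated desilylation under buffered acidic conditions should remove the three TBS groups and keep the acetonide, while avoiding base that could eliminate the β-alkoxy ketone.

Step 17
Reactants: 29 triol
Product: 33 lactone enone, via hydroxy enal 30 (not isolated), via lactol 31 (not isolated), via hydroxy lactone 32 (not isolated)
Conditions: MnO2 (activated, excess), CH2Cl2, rt
Reagents that add atoms: none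
Why: Chemoselective allylic oxidation with MnO2: the primary allylic alcohol gives enal 30, which closes with the C8a hydroxyl to the trans-fused lactol 31 and is oxidized on to the α-methylene-γ-butyrolactone 32, and the secondary allylic alcohol then gives the (E)-enone; the ring fusion stereochemistry is already fixed at C3a and C8a.

Step 18
Reactants: 33 lactone enone
Product: 34 diol
Conditions: CF3CO2H/H2O (9:1), 0 °C
Reagents that add atoms: none
Why: Acid hydrolysis of the trans-fused (strained) isopropylidene acetal should free the C7 and C8 hydroxyls; lactone, enone and β-hydroxy ketone should tolerate brief cold acid.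

Step 19
Reactants: 34 diol; 35 (R)-2-methylbutanoic acid
Product: 36 target
Conditions: DCC, DMAP (cat.), CH2Cl2, 0 °C
Reagents that add atoms: none
Why: Steglich esterification should acylate only the secondary C8 hydroxyl, the tertiary C7 hydroxyl being inert, and the low temperature should preserve the α-stereocentre of the acid.

**Compound list**

1 | 2,3-O-isopropylidene-L-threitol, [(4S,5S)-2,2-dimethyl-1,3-dioxolane-4,5-diyl]dimethanol | OC[C@@H]1OC(C)(C)O[C@H]1CO | starting material
2 | mono-PMB ether, [(4S,5S)-5-{[(4-methoxybenzyl)oxy]methyl}-2,2-dimethyl-1,3-dioxolan-4-yl]methanol | OC[C@@H]1OC(C)(C)O[C@H]1COCc1ccc(OC)cc1 | intermediate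
3 | (4R,5S)-5-{[(4-methoxybenzyl)oxy]methyl}-2,2-dimethyl-1,3-dioxolane-4-carbaldehyde | O=C[C@@H]1OC(C)(C)O[C@H]1COCc1ccc(OC)cc1 | intermediate (not isolated)
4 | (4R,5S)-5-{[(4-methoxybenzyl)oxy]methyl}-2,2-dimethyl-1,3-dioxolane-4-carboxylic acid | OC(=O)[C@@H]1OC(C)(C)O[C@H]1COCc1ccc(OC)cc1 | intermediate
5 | (E)-but-2-en-1-ol | C/C=C/CO | starting material
6 | (E)-but-2-enyl ester of 4 | C/C=C/COC(=O)[C@@H]1OC(C)(C)O[C@H]1COCc1ccc(OC)cc1 | intermediate
7 | O-trimethylsilyl O-(E)-but-2-enyl ketene acetal of 6, OSiMe3 cis to the ring oxygen | C/C=C/CO/C(O[Si](C)(C)C)=C1/OC(C)(C)O[C@H]1COCc1ccc(OC)cc1 | intermediate (not isolated)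
8 | trimethylsilyl ester of 9 | C=C[C@H](C)[C@]1(C(=O)O[Si](C)(C)C)OC(C)(C)O[C@H]1COCc1ccc(OC)cc1 | intermediate (not isolated)
9 | (4S,5S)-4-[(2S)-but-3-en-2-yl]-5-{[(4-methoxybenzyl)oxy]methyl}-2,2-dimethyl-1,3-dioxolane-4-carboxylic acid | C=C[C@H](C)[C@]1(C(=O)O)OC(C)(C)O[C@H]1COCc1ccc(OC)cc1 | intermediate
10 | (E)-1-bromoprop-1-ene | C/C=C/Br | starting material
11 | (E)-prop-1-enyllithium | C/C=C/[Li] | intermediate (not isolated)
12 | dilithium gem-diolate of ketone 13 | C=C[C@H](C)[C@]1(C(O[Li])(O[Li])/C=C/C)OC(C)(C)O[C@H]1COCc1ccc(OC)cc1 | intermediate (not isolated)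
13 | (E)-1-[(4S,5S)-4-[(2S)-but-3-en-2-yl]-5-{[(4-methoxybenzyl)oxy]methyl}-2,2-dimethyl-1,3-dioxolan-4-yl]but-2-en-1-one | C=C[C@H](C)[C@]1(C(=O)/C=C/C)OC(C)(C)O[C@H]1COCc1ccc(OC)cc1 | intermediate
14 | allylic alcohol from 13, (E)-1-hydroxybut-2-enyl side chain, both carbinol epimers | C=C[C@H](C)[C@]1(C(O)/C=C/C)OC(C)(C)O[C@H]1COCc1ccc(OC)cc1 | intermediate
15 | TBS ether of 14 | C=C[C@H](C)[C@]1(C(O[Si](C)(C)C(C)(C)C)/C=C/C)OC(C)(C)O[C@H]1COCc1ccc(OC)cc1 | intermediate
16 | methyl ketone, vinyl group of 15 converted to acetyl (future C5) | CC(=O)[C@H](C)[C@]1(C(O[Si](C)(C)C(C)(C)C)/C=C/C)OC(C)(C)O[C@H]1COCc1ccc(OC)cc1 | intermediate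
17 | primary alcohol, PMB removed from 16 | CC(=O)[C@H](C)[C@]1(C(O[Si](C)(C)C(C)(C)C)/C=C/C)OC(C)(C)O[C@H]1CO | intermediate
18 | aldehyde at the future C8a | CC(=O)[C@H](C)[C@]1(C(O[Si](C)(C)C(C)(C)C)/C=C/C)OC(C)(C)O[C@H]1C=O | intermediate
19 | prop-2-yn-1-ol | C#CCO | starting material
20 | (trimethylsilyl)methylmagnesium chloride | C[Si](C)(C)C[Mg]Cl | starting material
21 | (Z)-alkenylmagnesium chloride alkoxide from 19 and 20, Mg cis to CH2O | C[Si](C)(C)C/C(CO[Mg]Cl)=C/[Mg]Cl | intermediate (not isolated)
22 | (E)-3-iodo-2-[(trimethylsilyl)methyl]prop-2-en-1-ol, I cis to CH2OH | C[Si](C)(C)C/C(CO)=C/I | intermediate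
23 | TBS ether of 22 | C[Si](C)(C)C/C(CO[Si](C)(C)C(C)(C)C)=C/I | intermediate
24 | alkenylchromium dichloride from 23 | C[Si](C)(C)C/C(CO[Si](C)(C)C(C)(C)C)=C/[Cr](Cl)Cl | intermediate (not isolated)
25 | C8a allylic alcohol, threo to the C8 oxygen, carrying the allylsilane | CC(=O)[C@H](C)[C@]1(C(O[Si](C)(C)C(C)(C)C)/C=C/C)OC(C)(C)O[C@H]1[C@H](O)/C=C(/C[Si](C)(C)C)CO[Si](C)(C)C(C)(C)C | intermediate
26 | C8a O-TBS ether of 25, ketone still free | CC(=O)[C@H](C)[C@]1(C(O[Si](C)(C)C(C)(C)C)/C=C/C)OC(C)(C)O[C@H]1[C@H](O[Si](C)(C)C(C)(C)C)/C=C(/C[Si](C)(C)C)CO[Si](C)(C)C(C)(C)C | intermediate (not isolated)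
27 | terminal TBS enol ether of 26, key-step substrate | C=C(O[Si](C)(C)C(C)(C)C)[C@H](C)[C@]1(C(O[Si](C)(C)C(C)(C)C)/C=C/C)OC(C)(C)O[C@H]1[C@H](O[Si](C)(C)C(C)(C)C)/C=C(/C[Si](C)(C)C)CO[Si](C)(C)C(C)(C)C | intermediate
28 | cycloheptanone with trans-fused acetonide (C7/C8), OTBS at C8a and 3-(TBSO)prop-1-en-2-yl at C3a, trans to each other | C=C(CO[Si](C)(C)C(C)(C)C)[C@H]1CC(=O)[C@H](C)[C@]2(C(O[Si](C)(C)C(C)(C)C)/C=C/C)OC(C)(C)O[C@H]2[C@@H]1O[Si](C)(C)C(C)(C)C | intermediate
29 | triol from 28 | C=C(CO)[C@H]1CC(=O)[C@H](C)[C@]2(C(O)/C=C/C)OC(C)(C)O[C@H]2[C@@H]1O | intermediate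
30 | hydroxy enal | C=C(C=O)[C@H]1CC(=O)[C@H](C)[C@]2(C(O)/C=C/C)OC(C)(C)O[C@H]2[C@@H]1O | intermediate (not isolated)
31 | trans-fused α-methylene lactol | C=C1C(O)O[C@@H]2[C@@H]1CC(=O)[C@H](C)[C@]3(C(O)/C=C/C)OC(C)(C)O[C@H]32 | intermediate (not isolated)
32 | α-methylene lactone with side-chain allylic alcohol | C=C1C(=O)O[C@@H]2[C@@H]1CC(=O)[C@H](C)[C@]3(C(O)/C=C/C)OC(C)(C)O[C@H]32 | intermediate (not isolated)
33 | α-methylene lactone, (E)-butenoyl ketone, C7/C8 acetonide | C=C1C(=O)O[C@@H]2[C@@H]1CC(=O)[C@H](C)[C@]3(C(=O)/C=C/C)OC(C)(C)O[C@H]32 | intermediate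
34 | C7,C8-diol, target without the ester | C=C1C(=O)O[C@@H]2[C@@H]1CC(=O)[C@H](C)[C@@](O)(C(=O)/C=C/C)[C@H]2O | intermediate
35 | (R)-2-methylbutanoic acid | CC[C@@H](C)C(=O)O | starting material
36 | (3aR,6R,7S,8S,8aR)-7-[(2E)-but-2-enoyl]-7-hydroxy-6-methyl-3-methylidene-2,5-dioxooctahydro-2H-cyclohepta[b]furan-8-yl (2R)-2-methylbutanoate | C=C1C(=O)O[C@@H]2[C@@H]1CC(=O)[C@H](C)[C@@](O)(C(=O)/C=C/C)[C@H]2OC(=O)[C@H](C)CC | target

**Step count and risks**

Total steps: 19. Longest linear sequence: 17 (steps 1–10 and 13–19); steps 11–12 make the coupling partner 23.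

Steps most likely to fail:

1. Step 15. The seven-membered closure may be too slow, so that the radical cation is trapped by methanol or loses its silyl group before the C–C bond forms, or the face selectivity at C3a may leak. The fallback is a Tsuji–Trost closure of the same bond and sets out from aldehyde 18. Coupling under the conditions of step 13 with 2-(iodomethylidene)propane-1,3-diyl diacetate F1 (from commercial 1,3-diacetoxyacetone by Wittig iodomethylenation with Ph3P=CHI) should give the bis-acetate allylic alcohol F2. TBSOTf/Et3N as in step 14 should give the bis-silylated enol ether F3. Pd(PPh3)4 with tetrabutylammonium difluorotriphenylsilicate should unmask the enolate and ionize one allylic acetate; attack of the enolate at C3a of the π-allyl complex of divalent palladium (7-exo allylic alkylation) should give the acetoxymethyl cycloheptanone F4. Methanolysis (K2CO3, MeOH) should give the allylic alcohol F5, and HF·pyridine returns the route to triol 29.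

2. Step 13. Facial selectivity may be poor, because the ligand must override the substrate's Felkin–Anh preference. The fallback sets out from aldehyde 18 and iodide 23. The coupling is run without the chiral ligand so that the substrate-preferred C8a epimer F6 dominates. Mitsunobu inversion (4-nitrobenzoic acid, PPh3, diisopropyl azodicarboxylate) should give the inverted 4-nitrobenzoate F7, and K2CO3/MeOH returns the route to alcohol 25.

3. Step 19. Acylation of the hindered secondary hydroxyl may be slow, and forcing with base risks retro-aldol cleavage of the β-hydroxy ketone or epimerization of the acylating agent. The fallback sets out from diol 34 and acid 35 and activates the alcohol, not the acid. Acid 35 with oxalyl chloride should give (R)-2-methylbutanoyl chloride F8. Diol 34 with Bu2SnO should give the dibutylstannylene acetal F9, which should be acylated by F8 at the secondary oxygen at room temperature without amine base, returning the route at target 36.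

**Further compounds**

F1 | step 15 | 2-(iodomethylidene)propane-1,3-diyl diacetate | CC(=O)OCC(=CI)COC(C)=O
F2 | step 15 | C8a allylic alcohol carrying the bis(acetoxymethyl)vinyl group | CC(=O)[C@H](C)[C@]1(C(O[Si](C)(C)C(C)(C)C)/C=C/C)OC(C)(C)O[C@H]1[C@H](O)C=C(COC(C)=O)COC(C)=O
F3 | step 15 | C8a O-TBS ether and terminal TBS enol ether of F2 | C=C(O[Si](C)(C)C(C)(C)C)[C@H](C)[C@]1(C(O[Si](C)(C)C(C)(C)C)/C=C/C)OC(C)(C)O[C@H]1[C@H](O[Si](C)(C)C(C)(C)C)C=C(COC(C)=O)COC(C)=O
F4 | step 15 | cycloheptanone with 3-acetoxyprop-1-en-2-yl at C3a | C=C(COC(C)=O)[C@H]1CC(=O)[C@H](C)[C@]2(C(O[Si](C)(C)C(C)(C)C)/C=C/C)OC(C)(C)O[C@H]2[C@@H]1O[Si](C)(C)C(C)(C)C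
F5 | step 15 | cycloheptanone with 3-hydroxyprop-1-en-2-yl at C3a, two TBS ethers left | C=C(CO)[C@H]1CC(=O)[C@H](C)[C@]2(C(O[Si](C)(C)C(C)(C)C)/C=C/C)OC(C)(C)O[C@H]2[C@@H]1O[Si](C)(C)C(C)(C)C
F6 | step 13 | C8a epimer of 25 | CC(=O)[C@H](C)[C@]1(C(O[Si](C)(C)C(C)(C)C)/C=C/C)OC(C)(C)O[C@H]1[C@@H](O)/C=C(/C[Si](C)(C)C)CO[Si](C)(C)C(C)(C)C
F7 | step 13 | 4-nitrobenzoate of 25 | CC(=O)[C@H](C)[C@]1(C(O[Si](C)(C)C(C)(C)C)/C=C/C)OC(C)(C)O[C@H]1[C@H](OC(=O)c1ccc(cc1)[N+](=O)[O-])/C=C(/C[Si](C)(C)C)CO[Si](C)(C)C(C)(C)C
F8 | step 19 | (R)-2-methylbutanoyl chloride | CC[C@@H](C)C(=O)Cl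
F9 | step 19 | C7,C8-O-dibutylstannylene acetal of 34 | C=C1C(=O)O[C@@H]2[C@@H]1CC(=O)[C@H](C)[C@]3(C(=O)/C=C/C)O[Sn](CCCC)(CCCC)O[C@H]32
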